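**Plan**

- Retrosynthesis: ring C is opened at O1–C2 (lactol dehydration) to a 2-hydroxyaryl α-formyl deoxybenzoin. C3–C4 is then cut as the reverse of a 1,2-aroyl shift in a chalcone oxide. The oxirane goes back to an enone, its Cα=Cβ bond (later C2–C3) to an aldol pair, and C4–C4a to acylation of a phenol.
- Enabling feature: C3 of ring C carries ring B and is bonded to the C4 carbonyl. In a chalcone oxide this C3 is the benzylic oxirane carbon, whose cation is stabilised by the 2-methoxyphenyl ring B. The ring A aroyl group can therefore move onto it while the neighbouring oxirane carbon becomes the C2 aldehyde.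
- Forward: the ring A ketone and the ring B aldehyde (two steps each) are joined by Claisen–Schmidt condensation. Epoxidation and BF3-induced rearrangement give the branched 1,2-diaryl three-carbon chain. Ring C closes last, by O1–C2 bond formation and dehydration, once hydrogenolysis has freed the ring A phenol.
- Stereochemistry: the target has no stereocentre. The racemic trans oxirane only relays the E geometry of the enone, and both of its centres are consumed in the rearrangement.

Key step: step 7

Remark: compounds 11, 13, 14, 15 and 16 are racemic. The SMILES of 13 shows one enantiomer of the trans pair. Compound 14 is written as the keto aldehyde although it should exist largely as its hydroxymethylene enol.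

**Route**

Step 1
Reactants: 1 3,4,5-trimethoxyphenol; 2 acetic acid
Product: 4 1-(2-hydroxy-4,5,6-trimethoxyphenyl)ethan-1-one, via difluoroboron chelate 3 (not isolated)
Conditions: AcOH (reagent and solvent), BF3·OEt2 (3 equiv), 90 °C; then 10% aq. NaOAc, 20 °C
Reagents that add atoms: acetic acid (2), CC(=O)O
Why: BF3-mediated Friedel–Crafts C-acylation of an electron-rich phenol (Fries-type) can only occur at the two equivalent positions ortho to the hydroxyl group because the para position carries a methoxy group, and the O–BF2 chelate of the product resists a second acylation until the aqueous quench hydrolyses it.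

Step 2
Reactants: 4 1-(2-hydroxy-4,5,6-trimethoxyphenyl)ethan-1-one; 5 benzyl bromide
Product: 6 1-[2-(benzyloxy)-4,5,6-trimethoxyphenyl]ethan-1-one
Conditions: BnBr (1.2 equiv), K2CO3 (2 equiv), DMF, 60 °C
Reagents that add atoms: benzyl bromide (5), BrCc1ccccc1
Why: Williamson etherification of the chelated ortho-hydroxy ketone should proceed in warm DMF, where carbonate deprotonates the phenol but not the methyl ketone, so only O-benzylation is expected.

Step 3
Reactants: 7 2,3-dihydroxybenzaldehyde; 5 benzyl bromide
Product: 9 3-(benzyloxy)-2-hydroxybenzaldehyde, via disodium dianion 8 (not isolated)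
Conditions: NaH (2.2 equiv), DMSO, 20 °C; then BnBr (1.0 equiv), 20 °C; aq. HCl work-up
Reagents that add atoms: benzyl bromide (5), BrCc1ccccc1
Why: Williamson etherification of the catechol dianion is site-selective because the 2-oxide is conjugated to and chelated with the formyl group, so the 3-oxide is the stronger nucleophile and should take the single equivalent of benzyl bromide.

Step 4
Reactants: 9 3-(benzyloxy)-2-hydroxybenzaldehyde
Product: 10 3-(benzyloxy)-2-methoxybenzaldehyde
Conditions: MeI (1.5 equiv), K2CO3 (2 equiv), DMF, 20 °C
Reagents that add atoms: iodomethane, CI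
Why: Williamson methylation of the one remaining phenol is unambiguous, and the non-enolisable aldehyde and the benzyl ether are inert to carbonate and iodomethane.

Step 5
Reactants: 6 1-[2-(benzyloxy)-4,5,6-trimethoxyphenyl]ethan-1-one; 10 3-(benzyloxy)-2-methoxybenzaldehyde
Product: 12 (2E)-1-[2-(benzyloxy)-4,5,6-trimethoxyphenyl]-3-[3-(benzyloxy)-2-methoxyphenyl]prop-2-en-1-one, via aldol adduct 11 (not isolated)
Conditions: KOH (50% aq.), EtOH, 20 °C
Reagents that add atoms: none
Why: Claisen–Schmidt condensation pairs the only enolisable partner (the methyl ketone) with a non-enolisable aldehyde, and E1cB dehydration of the aldol adduct should give the thermodynamically preferred E enone.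

Step 6
Reactants: 12 (2E)-1-[2-(benzyloxy)-4,5,6-trimethoxyphenyl]-3-[3-(benzyloxy)-2-methoxyphenyl]prop-2-en-1-one
Product: 13 racemic trans-[2-(benzyloxy)-4,5,6-trimethoxyphenyl]{3-[3-(benzyloxy)-2-methoxyphenyl]oxiran-2-yl}methanone
Conditions: 30% aq. H2O2, 2 M aq. NaOH, MeOH–THF, 0 to 20 °C
Reagents that add atoms: hydrogen peroxide, OO
Why: Weitz–Scheffer epoxidation (conjugate addition of hydroperoxide, then closure of the enolate onto oxygen with loss of hydroxide) should give the trans oxirane from the E enone as a racemate since no chiral influence is present, and the benzyl ether on the ring A oxygen excludes the Algar–Flynn–Oyamada flavonol pathway.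

Step 7
Reactants: 13 racemic trans-[2-(benzyloxy)-4,5,6-trimethoxyphenyl]{3-[3-(benzyloxy)-2-methoxyphenyl]oxiran-2-yl}methanone
Product: 14 3-[2-(benzyloxy)-4,5,6-trimethoxyphenyl]-2-[3-(benzyloxy)-2-methoxyphenyl]-3-oxopropanal
Conditions: BF3·OEt2 (0.5 equiv), CH2Cl2, 0 to 20 °C, short reaction time; cold pH 7 phosphate buffer quench; crude product taken on directly
Reagents that add atoms: none
Why: BF3 binds the oxirane oxygen and the C–O bond at the benzylic carbon (the later C3, bearing ring B) ionises, because the 2-methoxyphenyl group stabilises positive charge there while the other oxirane carbon is deactivated by the adjacent carbonyl group; the ring A aroyl group then shifts from that neighbouring carbon to the cationic centre, which creates the C3–C4 bond, and the carbon it leaves collapses with its O–BF3 substituent to the formyl group that becomes C2. The closest known reaction type is the Lewis acid Meinwald rearrangement of α,β-epoxy ketones with acyl migration, the established behaviour of chalcone oxides that leads to α-formyl deoxybenzoins. No ring is closed in this step. Both oxirane stereocentres are consumed, and the one new CH centre lies between two carbonyl groups, should exist mainly as the hydroxymethylene enol and needs no control. The selectivity needed is opening at the aryl-bearing carbon followed by aroyl rather than hydride migration: the electron-rich ring B fixes the site of ionisation, the acyl shift is the normal course for such benzylic cations, and the benzyl ether on the ring A oxygen keeps that oxygen from adding to the cation as a free phenol would. A sub-stoichiometric charge of Lewis acid, a short reaction time and a cold neutral quench are chosen to limit retro-Claisen loss of the formyl group.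

Step 8
Reactants: 14 3-[2-(benzyloxy)-4,5,6-trimethoxyphenyl]-2-[3-(benzyloxy)-2-methoxyphenyl]-3-oxopropanal
Product: 17 3-(3-hydroxy-2-methoxyphenyl)-5,6,7-trimethoxy-4H-chromen-4-one (the target), via diphenol keto aldehyde 15 (not isolated), via 2-hydroxyisoflavanone lactol 16 (not isolated)
Conditions: H2 (1 atm), 10% Pd/C, EtOAc, 20 °C; filter; then p-TsOH·H2O (cat.), THF, 50 °C
Reagents that add atoms: none
Why: Hydrogenolysis over palladium on carbon should cleave both aryl benzyl ethers, after which the freed ring A phenol adds to the formyl group in a 6-exo-trig lactol closure (O1–C2) and acid-catalysed dehydration gives the conjugated 4-pyranone, which has no stereocentre.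

**Compound list**

1 | 3,4,5-trimethoxyphenol | COc1cc(O)cc(OC)c1OC | starting material
2 | acetic acid | CC(=O)O | starting material
3 | 2,2-difluoro-5,6,7-trimethoxy-4-methyl-1,3,2-benzodioxaborinine (O–BF2 chelate of 4, not isolated) | CC1=[O+][B-](F)(F)Oc2cc(OC)c(OC)c(OC)c12 | intermediate
4 | 1-(2-hydroxy-4,5,6-trimethoxyphenyl)ethan-1-one | CC(=O)c1c(O)cc(OC)c(OC)c1OC | intermediate
5 | benzyl bromide | BrCc1ccccc1 | starting material
6 | 1-[2-(benzyloxy)-4,5,6-trimethoxyphenyl]ethan-1-one | CC(=O)c1c(OCc2ccccc2)cc(OC)c(OC)c1OC | intermediate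
7 | 2,3-dihydroxybenzaldehyde | O=Cc1cccc(O)c1O | starting material
8 | disodium 3-formylbenzene-1,2-diolate (not isolated) | [Na+].[Na+].[O-]c1cccc(C=O)c1[O-] | intermediate
9 | 3-(benzyloxy)-2-hydroxybenzaldehyde | O=Cc1cccc(OCc2ccccc2)c1O | intermediate
10 | 3-(benzyloxy)-2-methoxybenzaldehyde | COc1c(C=O)cccc1OCc1ccccc1 | intermediate
11 | 1-[2-(benzyloxy)-4,5,6-trimethoxyphenyl]-3-[3-(benzyloxy)-2-methoxyphenyl]-3-hydroxypropan-1-one (racemic aldol adduct, not isolated) | O=C(CC(O)c1cccc(OCc2ccccc2)c1OC)c1c(OCc2ccccc2)cc(OC)c(OC)c1OC | intermediate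
12 | (2E)-1-[2-(benzyloxy)-4,5,6-trimethoxyphenyl]-3-[3-(benzyloxy)-2-methoxyphenyl]prop-2-en-1-one | O=C(/C=C/c1cccc(OCc2ccccc2)c1OC)c1c(OCc2ccccc2)cc(OC)c(OC)c1OC | intermediate
13 | racemic trans-[2-(benzyloxy)-4,5,6-trimethoxyphenyl]{3-[3-(benzyloxy)-2-methoxyphenyl]oxiran-2-yl}methanone, (2R,3S) enantiomer drawn | O=C([C@@H]1O[C@H]1c1cccc(OCc2ccccc2)c1OC)c1c(OCc2ccccc2)cc(OC)c(OC)c1OC | intermediate
14 | 3-[2-(benzyloxy)-4,5,6-trimethoxyphenyl]-2-[3-(benzyloxy)-2-methoxyphenyl]-3-oxopropanal (racemic, enolisable) | O=CC(c1cccc(OCc2ccccc2)c1OC)C(=O)c1c(OCc2ccccc2)cc(OC)c(OC)c1OC | intermediate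
15 | 3-(2-hydroxy-4,5,6-trimethoxyphenyl)-2-(3-hydroxy-2-methoxyphenyl)-3-oxopropanal (not isolated) | O=CC(c1cccc(O)c1OC)C(=O)c1c(O)cc(OC)c(OC)c1OC | intermediate
16 | 2-hydroxy-3-(3-hydroxy-2-methoxyphenyl)-5,6,7-trimethoxy-2,3-dihydro-4H-chromen-4-one (not isolated) | COc1cc2c(c(OC)c1OC)C(=O)C(c1cccc(O)c1OC)C(O)O2 | intermediate
17 | 3-(3-hydroxy-2-methoxyphenyl)-5,6,7-trimethoxy-4H-chromen-4-one | COc1cc2occ(-c3cccc(O)c3OC)c(=O)c2c(OC)c1OC | target

**Step count**

Total: 8 steps. Longest linear sequence: 6 steps (steps 1, 2, 5, 6, 7, 8; the aldehyde branch through steps 3, 4, 5, 6, 7, 8 is equally long).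

**Steps most likely to fail**

Step 7. The oxirane may ionise without the aroyl shift: a hydride shift would lead to a 1,2-diketone, and an ether oxygen of ring A or fluoride may trap the benzylic cation. The formyl group may also be lost by retro-Claisen cleavage during quench or handling. The fallback leaves the route at chalcone 12 and replaces steps 6 to 8. Oxidative rearrangement of 12 with Tl(NO3)3·3H2O (trivalent thallium) in MeOH–HC(OMe)3 at 20 °C moves ring B from Cβ to Cα instead of moving the aroyl group. It should give the dimethyl acetal 1-[2-(benzyloxy)-4,5,6-trimethoxyphenyl]-2-[3-(benzyloxy)-2-methoxyphenyl]-3,3-dimethoxypropan-1-one F1, which has the same branched skeleton with C2 masked. Hydrogenolysis (H2, 10% Pd/C, EtOAc–MeOH) should then give the diphenol acetal 1-(2-hydroxy-4,5,6-trimethoxyphenyl)-2-(3-hydroxy-2-methoxyphenyl)-3,3-dimethoxypropan-1-one F2. Warming F2 with HCl in MeOH should close ring C through the 2-methoxyisoflavanone 3-(3-hydroxy-2-methoxyphenyl)-2,5,6,7-tetramethoxy-2,3-dihydro-4H-chromen-4-one F3, which expels methanol. The fallback rejoins the route at target 17.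

Step 8. While the benzyl ethers are still being cleaved, the enolised formyl ketone may be hydrogenated or may lose its formyl group, and the new pyranone double bond may be reduced if closure takes place on the catalyst. The fallback sets out from 14 and masks the formyl group as a vinylogous amide before any hydrogen is used. Condensation of 14 with Me2NH (2 M in THF, EtOH, 20 °C) should give the enaminone (2E)-1-[2-(benzyloxy)-4,5,6-trimethoxyphenyl]-2-[3-(benzyloxy)-2-methoxyphenyl]-3-(dimethylamino)prop-2-en-1-one F4; the alkene geometry is of no consequence. Hydrogenolysis (H2, 10% Pd/C, EtOAc), which the vinylogous amide should survive, would give (2E)-3-(dimethylamino)-1-(2-hydroxy-4,5,6-trimethoxyphenyl)-2-(3-hydroxy-2-methoxyphenyl)prop-2-en-1-one F5. Warming F5 in AcOH should close it by addition of the phenol and elimination of dimethylamine, which is the standard end game of the deoxybenzoin-enaminone isoflavone synthesis. The fallback rejoins the route at target 17.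

Step 3. Site selectivity in the dianion alkylation may be lost, through benzylation at the chelated 2-oxide or double benzylation. The fallback sets out from 7 and swaps selective protection for selective deprotection. Exhaustive benzylation (BnBr 2.5 equiv, K2CO3, DMF, 60 °C) should give 2,3-bis(benzyloxy)benzaldehyde F6. MgBr2·OEt2 in toluene–Et2O at reflux should then cleave only the benzyl ether ortho to the formyl group, because magnesium is held between the carbonyl and the 2-ether oxygen and delivers bromide to that benzyl group alone. The fallback rejoins the route at 9.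

Further compounds
F1 | step 7 | 1-[2-(benzyloxy)-4,5,6-trimethoxyphenyl]-2-[3-(benzyloxy)-2-methoxyphenyl]-3,3-dimethoxypropan-1-one (racemic) | COC(OC)C(c1cccc(OCc2ccccc2)c1OC)C(=O)c1c(OCc2ccccc2)cc(OC)c(OC)c1OC
F2 | step 7 | 1-(2-hydroxy-4,5,6-trimethoxyphenyl)-2-(3-hydroxy-2-methoxyphenyl)-3,3-dimethoxypropan-1-one (racemic) | COC(OC)C(c1cccc(O)c1OC)C(=O)c1c(O)cc(OC)c(OC)c1OC
F3 | step 7 | 3-(3-hydroxy-2-methoxyphenyl)-2,5,6,7-tetramethoxy-2,3-dihydro-4H-chromen-4-one (racemic, not isolated) | COc1cc2c(c(OC)c1OC)C(=O)C(c1cccc(O)c1OC)C(OC)O2
F4 | step 8 | (2E)-1-[2-(benzyloxy)-4,5,6-trimethoxyphenyl]-2-[3-(benzyloxy)-2-methoxyphenyl]-3-(dimethylamino)prop-2-en-1-one | CN(C)/C=C(\c1cccc(OCc2ccccc2)c1OC)C(=O)c1c(OCc2ccccc2)cc(OC)c(OC)c1OC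
F5 | step 8 | (2E)-3-(dimethylamino)-1-(2-hydroxy-4,5,6-trimethoxyphenyl)-2-(3-hydroxy-2-methoxyphenyl)prop-2-en-1-one | CN(C)/C=C(\c1cccc(O)c1OC)C(=O)c1c(O)cc(OC)c(OC)c1OC
F6 | step 3 | 2,3-bis(benzyloxy)benzaldehyde | O=Cc1cccc(OCc2ccccc2)c1OCc1ccccc1
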